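The J.Q I can count at the end of this flask is a remnant of a pool, J plus J.Q, which the dimerisation of J drains.

X 0.050 M; Q 1.00 equiv; time 2.5 d

    X + J.Q → X.J.Q (k1 = 7.8 × 10⁻⁴ L mol⁻¹ s⁻¹)
    J + Q ⇌ J.Q (K2 = 28 L mol⁻¹, k2 = 0.0013 L mol⁻¹ s⁻¹)
    X ⇌ J, rate k3*(cs3 - [J]) while solid is left; crystals form when [J] > cs3 (cs3 = 21 mM, k3 = 7.6 × 10⁻⁵ s⁻¹)
    E ⇌ J.Q, rate k4*(cs4 - [J.Q]) while solid is left; crystals form when [J.Q] > cs4 (cs4 = 23 mM, k4 = 0.0012 s⁻¹)
    2 J → J2 (k5 = 0.0045 L mol⁻¹ s⁻¹)

- amount of J.Q and E together at 2.5 d, in percent of the X charged
- the change that raises the amount of J.Q and E together at 2.5 d, in percent of the X charged most ("none" if none brings more than 2 percentage points) (midnight / noon / autumn / dawn / none)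
- amount of J.Q and E together at 2.5 d, in percent of the X charged, after midnight

- midnight: doubling the dissolution coefficient of step 3, all else as stated
- noon: doubling the amount of Q, all else as stated
- autumn: doubling the solubility in step 4, all else as stated
- dawn: doubling the solubility in step 3, all else as stated

At the early end I take the whole charge c as pool at time zero, since the dissolution could deliver 689% of the charge by 2.5 d into a solution kept empty, if the solid never ran out, more than the charge itself. At the late end I treat binding as a pre-equilibrium, because the forward half-life of J by binding, 0.12 d with the other concentrations as charged, is far shorter than the run. So J.Q over J stands at g, the binding constant times [Q], which I hold at its charged value 1.4.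

Dimerisation then acts on the free fraction of the pool. Solving this second-order decay and joining the two ends gives pool over charge as 1/(1 + t/τ). Here the pool time τ, in which dimerisation halves a pool of the whole charge, is (1 + g) squared over 2 times 0.0045 L mol⁻¹ s⁻¹ times c, or 0.148 d.

The run lasts 16.9 pool times. With the fraction g/(1 + g) of the pool as J.Q, no E counted, and the step X + J.Q set aside as a risk I take, the amount asked, y, comes to 3.26%. Neither the dissolution coefficient nor a solubility stands in τ, so I expect midnight, dawn and autumn to bring nothing and yb, the amount after midnight, to equal y. Noon doubles g, lengthens τ to 0.371 d and gives 9.53%, a gain of 6.3 percentage points.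

The forecast gives 3.2% for y, noon as the best change and 2.9% for yb, holding that “this late decay largely forgets how fast the X dissolved”. This flask gives 3.85%, above my figure, and 3.73% after midnight. The best change is noon, which adds 5.9 points.

In the neighbour flask with 0.20 M of X, at the same equivalents and time, g with Q as charged is 5.60 and τ is 0.280 d. The run is then 8.93 pool times, and the same reckoning gives 8.55%. That flask reads 5.67%, lower than the reckoning. Its J2 holds 29.0%, and the species holding most of its X is X.J.Q, the product of the step I set aside, at 63.9%.

(The rate constants were set for the occasion.)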